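## Structural features

The target is a 2,3-trans dihydroflavonol: benzo ring A (C4a to C8a) is fused to the pyranone ring C (O1, C2, C3, C4), and ring B, a 4-hydroxyphenyl group, is attached to C2 by a single bond. Ring A carries a free hydroxyl at C5, chelated to the C4 ketone, and at C7 an ether oxygen bearing an (E)-4-hydroxy-3-methylbut-2-enyl chain. The two stereocentres are adjacent and trans, C2 (R, aryl) and C3 (R, hydroxyl); because the C3 hydroxyl raises the CIP rank of C3 above ring B, the 2R centre of the target has the same spatial arrangement as the 2S centre of the 3-unsubstituted flavanone. Fragile groups are the α-hydroxy-β-aryloxy ketone of ring C (base opens it by retro-oxa-Michael or quinone methide pathways, epimerises C2 and C3 and lets air oxidise it to the flavonol), the aryl allyl ether with its trisubstituted alkene (lost under hydrogenolysis, strong acid or peracid) and the C-nucleophilic phloroglucinol ring A. The real difficulty is twofold: absolute control at C2, a benzylic ether carbon with no resident directing group, and etherification of O7 alone among four hydroxyls without exposing the alkene to any later deprotection. The key step exploits that C2 is both benzylic to ring B and bound to O1: in an aryl benzyl ether its C–H bond is hydridic and lies six atoms from a carbenoid carbon placed at C3 beside the C4 carbonyl, so a 1,6 C–H insertion forges C2–C3 and closes ring C.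

## Logic of the disconnections

21 to 20. Two O–Si bonds are cut, at the ring-B oxygen and at the terminal allylic oxygen. Both are silyl ethers that fluoride removes in one operation without touching the alkene, the allyl aryl ether or the ketol. 20 has no free nucleophile except the chelated 5-hydroxyl and the 3-hydroxyl, so it is easier to handle than the tetrol. The forward step must stay close to neutral so that C2 and C3 are not disturbed.

20 to 15 and 19. The O7–CH2 bond of the allyl aryl ether is cut. This makes the route convergent and keeps the alkene away from every oxidation and reduction on the flavonoid core. The demand is that only O7 reacts. This is built into 15: the ring-B oxygen is silylated, O5 is hydrogen-bonded to the ketone and O3 is an alcohol. The allyl unit must also arrive without allylic transposition or loss of E geometry.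

19 to 18, 17 and 16. The allylic C–O bond at the chain terminus is cut (a C–H hydroxylation in the forward sense), followed by a protecting-group exchange. The five-carbon chain with its E alkene then comes from a commodity ester. The forward steps must oxidise the methyl group trans to the acetoxymethyl arm and later remove the acetate beside a silyl ether.

15 to 14. The O5–CH2 and O7–CH2 benzylic bonds are cut. These two ethers are what is left of the symmetric precursor, and they can be removed reductively before any alkene is present. 14 is fully protected and non-polar. Hydrogenolysis must spare the aryl silyl ether, the C4 ketone and the benzylic C2–O1 bond of ring C.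

14 to 11. The C3–O bond is cut. A carbenoid carbon cannot carry the hydroxyl, so it is added after ring closure, alpha to the C4 ketone, where the C2 aryl group directs it trans. One stereocentre and one oxygen are removed. The forward step must enolise without opening ring C and must oxidise the face opposite ring B (through 12 and 13).

11 to 10. The C2–C3 bond is cut, which opens ring C. One ring, one skeletal bond and the C2 stereocentre are traced back to an achiral, symmetric diazoketone in which ring B is simply the aryl group of an ether. The forward step must insert into the benzylic C–H bond and not add to O1, and a chiral catalyst must choose between two enantiotopic hydrogens. 10 differs from an all-benzyl version of this precursor in two points: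
- The ring-B oxygen carries a triisopropylsilyl group. Hydrogenolysis at 14 then frees O5 and O7 but not the ring-B phenol, so the later O7 etherification has no competing phenol and needs no pKa-based selectivity. The para-silyloxy group still activates the benzylic C–H bond as a donor.
- All three ring-A oxygens carry the same 4-silyloxybenzyl arm. The arms at O5 and O7 leave together, and because the arms are identical, alkylation beyond the intended stage in any of the etherification steps only gives the product of the following step.

10 to 8. The C=N2 bond is cut (diazo transfer through 9). The methyl ketone is the simplest stable precursor and avoids diazomethane and a hindered 2,6-dialkoxybenzoyl chloride. The forward step must activate the methyl group cleanly as a trifluoroacetyl ketone.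

8 to 7 and 4. The O–CH2 bond at the last, chelated ortho oxygen is cut. 7 has a single free hydroxyl, so there is nothing to select. The forward step must overcome the hydrogen bond to the ketone, which calls for a dipolar solvent and gentle heating, while the aryl silyl ethers survive anhydrous carbonate.

7 to 6 and 4. The O–CH2 bond at the first ortho oxygen is cut. The two ortho hydroxyls of 6 are equivalent, so no regiochemistry arises. The forward step should stop after one arm, which the strong hydrogen bond of the remaining hydroxyl favours; 7 is also the point from which the key step can be bypassed if necessary.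

6 to 5 and 4. The O–CH2 bond at the para oxygen is cut, which leads to a commodity triphenol. Adding the arms one per step, in the order of falling phenol acidity, keeps the amount of the ionisable bromide low at every stage and so limits C-benzylation of ring A. The forward step must favour the para hydroxyl over the two ortho hydroxyls.

4 to 3, 2 and 1. The C–Br bond, the benzylic C–H bond (reduction) and the O–Si bond are cut in turn. This leads to a commodity hydroxy aldehyde, with the phenol silylated first while it is the only hydroxyl.

## Other disconnections considered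

Alternative 1: The cut is the C3=C4 bond of a flav-3-ene. The diene A2, 1-ethenyl-2,4-bis(methoxymethoxy)-6-{[(1S)-1-[4-(methoxymethoxy)phenyl]prop-2-en-1-yl]oxy}benzene, would be closed with the second-generation Grubbs catalyst to the flav-3-ene A1, (2S)-5,7-bis(methoxymethoxy)-2-[4-(methoxymethoxy)phenyl]-2H-chromene, with loss of ethylene. Dihydroxylation anti to ring B and selective oxidation of the benzylic C4 hydroxyl would then have to follow.
- In its favour: ring-closing metathesis to 2H-chromenes is dependable and has no competing pathway of the ylide type. C2 could be set beforehand by a branched-selective allylic etherification of the ortho-vinylphenol with [Ir(cod)Cl]2 and a chiral phosphoramidite, a reaction whose enantioselectivity is easier to predict than that of a carbenoid insertion. On these two points it is the better plan.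
- Against it here: the key step creates no stereocentre and no oxygen function. Both C3 and C4 must be adjusted afterwards, where the chosen plan needs one oxidation because C4 is already a ketone. The ortho-vinylphenol costs extra steps. A1 is sensitive to acid (flavylium formation) and can lose its C2 configuration by reversible 6π ring opening. Three identical acetal groups give no handle on O7 and need acid for removal.
- Comparison: the two plans are equal in closing ring C late from a ring-A ether of the ring-B benzylic carbon, and their overall step counts are of the same order. The chosen plan is ahead in the number of redox adjustments after ring closure and in robustness of the intermediates.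

Alternative 2: The cut is C4–C4a. The erythro acid A4, (2R,3R)-3-[3,5-bis(benzyloxy)phenoxy]-3-[4-(benzyloxy)phenyl]-2-hydroxypropanoic acid, activated as its mixed anhydride with (CF3CO)2O, would acylate an ortho carbon of its own aryloxy ring to give A3, (2R,3R)-5,7-bis(benzyloxy)-2-[4-(benzyloxy)phenyl]-3-hydroxychroman-4-one.
- In its favour: both stereocentres and the 3-hydroxyl are in place before ring closure, so no oxidation follows the key step. This is better than the chosen plan. The two ortho positions of the phloroglucinol diether are equivalent and strongly activated, so regiochemistry is as unambiguous as in the chosen plan.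
- Against it here: A4 needs an aryl ether bond at a para-alkoxybenzylic carbon with defined configuration. The obvious route, opening a trans-glycidate with a C-nucleophilic phloroglucinol-type phenol, risks C-alkylation and partial SN1 character. The acylating medium releases CF3CO2H, which can ionise that same benzylic C–O bond and acylate the free 2-hydroxyl. A3 again has the same group on O7 and on the ring-B oxygen.
- Comparison: fewer steps after the key step, more before it, so overall step economy is about equal. The stereochemical risk is moved from one catalytic step to the preparation and survival of A4.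

Alternative 3: The cut is O1–C8a. With Cs2CO3, the benzylic hydroxyl of the anti aldol A6, (2R,3R)-2-(benzyloxy)-1-[2,4-bis(benzyloxy)-6-fluorophenyl]-3-[4-(benzyloxy)phenyl]-3-hydroxypropan-1-one, would displace the ortho fluoride to give A5, (2R,3R)-3,5,7-tris(benzyloxy)-2-[4-(benzyloxy)phenyl]chroman-4-one, with retention at both centres.
- In its favour: the ring closure is a simple addition–elimination on a fluoride ortho to the ketone and meta to both donors. Both stereocentres come from an aldol reaction whose outcome can be fixed by an auxiliary, and the 3-oxygen is already present. On predictability of relative configuration it is the better plan.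
- Against it here: A6 is a β-aryl-β-hydroxy ketone, so the alkoxide needed for cyclisation can also undergo retro-aldol cleavage, epimerisation at the α-alkoxy carbon and elimination. The anti glycolate aldol is the less accessible diastereomer. The fluorinated ring-A ketone adds steps. A5 once more does not distinguish O7.
- Comparison: the ring closure is as mild as that of the chosen plan and the step counts are comparable. The difference is that Alternative 3 relies on a stoichiometric auxiliary and a retro-aldol-prone intermediate, whereas the chosen plan creates ring, bond and stereocentre from an achiral precursor in one catalytic step.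

Key step: step 8

Assumption: the enantiomer of Rh2(PTTL)4 (dirhodium tetrakis[N-phthaloyl-tert-leucinate]) is taken to be the one that selects the benzylic hydrogen that leads to the 2S flavanone; the sense of induction is to be established on the first run.

## Route

Step 1
Reactants: 1 4-hydroxybenzaldehyde
Product: 2 4-(triisopropylsilyloxy)benzaldehyde
Conditions: i-Pr3SiCl, imidazole, DMF, rt
Reagents that add atoms: chlorotriisopropylsilane, CC(C)[Si](Cl)(C(C)C)C(C)C
Why: Silylation of the only hydroxyl under imidazole catalysis; the hindered aryl silyl ether is chosen because it should withstand carbonate, amide base, peracid and hydrogenolysis and still fall to fluoride at the end.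

Step 2
Reactants: 2 4-(triisopropylsilyloxy)benzaldehyde
Product: 3 [4-(triisopropylsilyloxy)phenyl]methanol
Conditions: NaBH4, MeOH, 0 °C
Reagents that add atoms: none
Why: Chemoselective hydride reduction of the aldehyde; an aryl triisopropylsilyl ether is inert to NaBH4 in cold methanol.

Step 3
Reactants: 3 [4-(triisopropylsilyloxy)phenyl]methanol
Product: 4 1-(bromomethyl)-4-(triisopropylsilyloxy)benzene
Conditions: CBr4, PPh3, CH2Cl2, 0 °C
Reagents that add atoms: carbon tetrabromide, BrC(Br)(Br)Br
Why: Appel bromination of a primary benzylic alcohol under neutral conditions; the electron-rich bromide ionises easily and is therefore used at once after filtration through silica.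

Step 4
Reactants: 5 2,4,6-trihydroxyacetophenone; 4 1-(bromomethyl)-4-(triisopropylsilyloxy)benzene
Product: 6 1-{2,6-dihydroxy-4-{[4-(triisopropylsilyloxy)phenyl]methoxy}phenyl}ethanone
Conditions: K2CO3 (1.05 equiv), acetone, rt, slow addition of 4 (1.0 equiv)
Reagents that add atoms: none
Why: Williamson etherification at the para hydroxyl, which is the most acidic one and the only one that is neither flanked by nor hydrogen-bonded to the acetyl group; one equivalent of base and bromide at room temperature should hold the reaction at the mono-ether. Any second alkylation is harmless, because it only gives 7 ahead of time.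

Step 5
Reactants: 6 1-{2,6-dihydroxy-4-{[4-(triisopropylsilyloxy)phenyl]methoxy}phenyl}ethanone; 4 1-(bromomethyl)-4-(triisopropylsilyloxy)benzene
Product: 7 1-{2-hydroxy-4,6-bis{[4-(triisopropylsilyloxy)phenyl]methoxy}phenyl}ethanone
Conditions: K2CO3, acetone, 50 °C, 4 (1.05 equiv)
Reagents that add atoms: none
Why: Williamson etherification of one of the two equivalent ortho hydroxyls; the hydroxyl that remains is held in a strong hydrogen bond to the ketone and resists alkylation in acetone, as in the usual preparation of 2-hydroxy-4,6-dialkoxyacetophenones.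

Step 6
Reactants: 7 1-{2-hydroxy-4,6-bis{[4-(triisopropylsilyloxy)phenyl]methoxy}phenyl}ethanone; 4 1-(bromomethyl)-4-(triisopropylsilyloxy)benzene
Product: 8 1-{2,4,6-tris{[4-(triisopropylsilyloxy)phenyl]methoxy}phenyl}ethanone
Conditions: K2CO3, DMF (anhydrous), 50 °C, 4 (1.3 equiv)
Reagents that add atoms: none
Why: Williamson etherification of the chelated hydroxyl, which needs the more dissociating solvent and gentle heating; it is the closing stage of the standard per-benzylation of phloroacetophenone. Anhydrous carbonate should leave the hindered aryl silyl ethers intact.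

Step 7
Reactants: 8 1-{2,4,6-tris{[4-(triisopropylsilyloxy)phenyl]methoxy}phenyl}ethanone
Product: 10 2-diazo-1-{2,4,6-tris{[4-(triisopropylsilyloxy)phenyl]methoxy}phenyl}ethanone, via trifluoroacetyl diketone 9 (not isolated)
Conditions: LiN(SiMe3)2, THF, −78 °C; CF3CO2CH2CF3; aq NH4Cl; then 4-AcNHC6H4SO2N3, Et3N, H2O (1 equiv), MeCN, rt
Reagents that add atoms: 4-acetamidobenzenesulfonyl azide, CC(=O)Nc1ccc(cc1)S(=O)(=O)N=[N+]=[N-] (the two diazo nitrogens of 10); 2,2,2-trifluoroethyl trifluoroacetate, O=C(OCC(F)(F)F)C(F)(F)F (the trifluoroacetyl group of 9 only, lost again)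
Why: Detrifluoroacetylative diazo transfer: the kinetic lithium enolate of the methyl ketone is C-trifluoroacetylated, and the activated 1,3-dicarbonyl 9 takes the diazo group from the sulfonyl azide while the trifluoroacetyl group leaves on the sulfonamide nitrogen. The shelf-stable azide and the absence of diazomethane keep the step safe.

Step 8
Reactants: 10 2-diazo-1-{2,4,6-tris{[4-(triisopropylsilyloxy)phenyl]methoxy}phenyl}ethanone
Product: 11 (2S)-5,7-bis{[4-(triisopropylsilyloxy)phenyl]methoxy}-2-[4-(triisopropylsilyloxy)phenyl]chroman-4-one
Conditions: Rh2(PTTL)4 (1 mol %, the antipode that gives 11), 4 Å sieves, CH2Cl2, 0 °C, slow addition of 10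
Reagents that add atoms: none
Why: The divalent rhodium carboxylate expels N2 from 10 to give an electrophilic carbenoid at the future C3, which engages one benzylic C–H bond of an ortho ether in a concerted, asynchronous three-centre transition state with hydride-transfer character, the developing positive charge at C2 being stabilised by O1 and by the para-silyloxyphenyl ring, so that C2–C3 forms as the metal departs. The closest known reaction type is the asymmetric intramolecular C–H insertion of 2-alkoxyaryl diazoketones to chroman-4-ones under chiral carboxylates of divalent rhodium. Ring C closes as a six-membered ring by 1,6-insertion through the array C3–C4–C4a–C8a–O1–C2; the 1,5-position is O1 and bears no hydrogen, so a five-membered insertion product cannot form. The new stereocentre C2 is controlled by the catalyst alone: the phthalimido walls of the tert-leucinate ligands differentiate the two enantiotopic hydrogens of the benzylic CH2, and the hydrogen whose replacement gives the 2S flavanone is the one selected (see the assumption). The two ortho ethers are equivalent by symmetry once the acyl group rotates, so there is no regiochemical question, and the arm on the para oxygen is out of reach. The selectivity the step needs is chemoselectivity for C–H insertion over attack of O1 on the carbenoid (oxonium ylide, then [1,2]-shift of the benzylic group to a benzofuranone) and over carbenoid dimerisation. It is secured by the doubly activated, hydridic benzylic C–H bond, by the low nucleophilicity of an aryl ether oxygen whose lone pair is delocalised into the acyl-bearing ring, by the bulky carboxylate ligands, and by low temperature and slow addition. The product forms under neutral conditions in which C2 cannot epimerise.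

Step 9
Reactants: 11 (2S)-5,7-bis{[4-(triisopropylsilyloxy)phenyl]methoxy}-2-[4-(triisopropylsilyloxy)phenyl]chroman-4-one
Product: 14 (2R,3R)-3-hydroxy-5,7-bis{[4-(triisopropylsilyloxy)phenyl]methoxy}-2-[4-(triisopropylsilyloxy)phenyl]chroman-4-one, via trimethylsilyl enol ether 12 (not isolated), via 3-trimethylsilyloxy ketone 13 (not isolated)
Conditions: Me3SiOTf, Et3N, CH2Cl2, 0 °C; pentane/aq NaHCO3 work-up, crude 12; mCPBA, CH2Cl2, −20 to 0 °C; aq citric acid, THF, rt
Reagents that add atoms: 3-chloroperoxybenzoic acid (mCPBA), OOC(=O)c1cccc(Cl)c1 (the C3 oxygen); trimethylsilyl trifluoromethanesulfonate, C[Si](C)(C)OS(=O)(=O)C(F)(F)F (the silyl group of 12 and 13 only)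
Why: Rubottom oxidation: soft enolisation gives 12 without a free enolate, so retro-oxa-Michael opening of ring C is avoided; the peracid epoxidises C3=C4 on the face opposite the C2 aryl group, silyl migration gives 13, and mild acid frees the hydroxyl. The trans product is also the thermodynamically preferred diequatorial isomer, and the unchanged C2 centre is now named R only because the CIP ranks change.

Step 10
Reactants: 14 (2R,3R)-3-hydroxy-5,7-bis{[4-(triisopropylsilyloxy)phenyl]methoxy}-2-[4-(triisopropylsilyloxy)phenyl]chroman-4-one
Product: 15 (2R,3R)-3,5,7-trihydroxy-2-[4-(triisopropylsilyloxy)phenyl]chroman-4-one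
Conditions: H2 (1 atm), 10% Pd/C, EtOAc, rt, stopped after 2 equiv H2
Reagents that add atoms: none
Why: Hydrogenolysis of the two acyclic aryl benzylic ethers on palladium; the aryl silyl ether, the ketone and the cyclic secondary C2–O1 ether react more slowly at one atmosphere in a non-protic solvent. Only O5 and O7 are freed, which prepares the selective etherification.

Step 11
Reactants: 16 3-methylbut-2-enyl acetate
Product: 17 (2E)-4-hydroxy-3-methylbut-2-en-1-yl acetate
Conditions: SeO2 (cat.), t-BuOOH, salicylic acid (cat.), CH2Cl2, rt
Reagents that add atoms: selenium dioxide, O=[Se]=O (oxygen donor, catalytic); tert-butyl hydroperoxide, CC(C)(C)OO (terminal oxidant that restores SeO2)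
Why: Riley allylic oxidation: ene reaction and [2,3]-sigmatropic shift hydroxylate the methyl group trans to the acetoxymethyl arm, which fixes the E geometry of the chain.

Step 12
Reactants: 17 (2E)-4-hydroxy-3-methylbut-2-en-1-yl acetate
Product: 18 (2E)-4-[(tert-butyldimethylsilyl)oxy]-3-methylbut-2-en-1-yl acetate
Conditions: t-BuMe2SiCl, imidazole, CH2Cl2, rt
Reagents that add atoms: tert-butylchlorodimethylsilane, CC(C)(C)[Si](C)(C)Cl
Why: Standard silylation of a primary allylic alcohol; it masks the terminus that stays an alcohol in the target.

Step 13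
Reactants: 18 (2E)-4-[(tert-butyldimethylsilyl)oxy]-3-methylbut-2-en-1-yl acetate
Product: 19 (2E)-4-[(tert-butyldimethylsilyl)oxy]-3-methylbut-2-en-1-ol
Conditions: K2CO3 (cat.), MeOH, 0 °C
Reagents that add atoms: none
Why: Base-catalysed transesterification removes the acetate; a primary alkyl silyl ether is stable to catalytic carbonate in cold methanol.

Step 14
Reactants: 15 (2R,3R)-3,5,7-trihydroxy-2-[4-(triisopropylsilyloxy)phenyl]chroman-4-one; 19 (2E)-4-[(tert-butyldimethylsilyl)oxy]-3-methylbut-2-en-1-ol
Product: 20 (2R,3R)-7-{[(2E)-4-[(tert-butyldimethylsilyl)oxy]-3-methylbut-2-en-1-yl]oxy}-3,5-dihydroxy-2-[4-(triisopropylsilyloxy)phenyl]chroman-4-one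
Conditions: PPh3, i-PrO2CN=NCO2i-Pr, THF, 0 °C to rt
Reagents that add atoms: none
Why: Mitsunobu etherification: the 7-hydroxyl is the only acidic, unchelated phenol of 15, so it alone acts as pronucleophile, while the primary allylic alcohol 19 is activated at phosphorus and displaced by SN2 without allylic transposition. The neutral medium protects C2 and C3.

Step 15
Reactants: 20 (2R,3R)-7-{[(2E)-4-[(tert-butyldimethylsilyl)oxy]-3-methylbut-2-en-1-yl]oxy}-3,5-dihydroxy-2-[4-(triisopropylsilyloxy)phenyl]chroman-4-one
Product: 21 (2R,3R)-3,5-dihydroxy-7-{[(2E)-4-hydroxy-3-methylbut-2-en-1-yl]oxy}-2-(4-hydroxyphenyl)chroman-4-one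
Conditions: Bu4NF, AcOH (1:1), THF, 0 °C to rt
Reagents that add atoms: none
Why: Fluoride cleaves both the aryl triisopropylsilyl ether and the primary tert-butyldimethylsilyl ether; buffering with acetic acid should keep the medium from becoming basic enough to open or epimerise the dihydroflavonol.

## Compound list

1 | 4-hydroxybenzaldehyde | O=Cc1ccc(O)cc1 | starting material
2 | 4-(triisopropylsilyloxy)benzaldehyde | O=Cc1ccc(O[Si](C(C)C)(C(C)C)C(C)C)cc1 | intermediate
3 | [4-(triisopropylsilyloxy)phenyl]methanol | OCc1ccc(O[Si](C(C)C)(C(C)C)C(C)C)cc1 | intermediate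
4 | 1-(bromomethyl)-4-(triisopropylsilyloxy)benzene | BrCc1ccc(O[Si](C(C)C)(C(C)C)C(C)C)cc1 | intermediate
5 | 2,4,6-trihydroxyacetophenone | CC(=O)c1c(O)cc(O)cc1O | starting material
6 | 1-{2,6-dihydroxy-4-{[4-(triisopropylsilyloxy)phenyl]methoxy}phenyl}ethanone | CC(=O)c1c(O)cc(OCc2ccc(O[Si](C(C)C)(C(C)C)C(C)C)cc2)cc1O | intermediate
7 | 1-{2-hydroxy-4,6-bis{[4-(triisopropylsilyloxy)phenyl]methoxy}phenyl}ethanone | CC(=O)c1c(O)cc(OCc2ccc(O[Si](C(C)C)(C(C)C)C(C)C)cc2)cc1OCc1ccc(O[Si](C(C)C)(C(C)C)C(C)C)cc1 | intermediate
8 | 1-{2,4,6-tris{[4-(triisopropylsilyloxy)phenyl]methoxy}phenyl}ethanone | CC(=O)c1c(OCc2ccc(O[Si](C(C)C)(C(C)C)C(C)C)cc2)cc(OCc2ccc(O[Si](C(C)C)(C(C)C)C(C)C)cc2)cc1OCc1ccc(O[Si](C(C)C)(C(C)C)C(C)C)cc1 | intermediate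
9 | 4,4,4-trifluoro-1-{2,4,6-tris{[4-(triisopropylsilyloxy)phenyl]methoxy}phenyl}butane-1,3-dione | O=C(CC(=O)C(F)(F)F)c1c(OCc2ccc(O[Si](C(C)C)(C(C)C)C(C)C)cc2)cc(OCc2ccc(O[Si](C(C)C)(C(C)C)C(C)C)cc2)cc1OCc1ccc(O[Si](C(C)C)(C(C)C)C(C)C)cc1 | intermediate (not isolated)
10 | 2-diazo-1-{2,4,6-tris{[4-(triisopropylsilyloxy)phenyl]methoxy}phenyl}ethanone | [N-]=[N+]=CC(=O)c1c(OCc2ccc(O[Si](C(C)C)(C(C)C)C(C)C)cc2)cc(OCc2ccc(O[Si](C(C)C)(C(C)C)C(C)C)cc2)cc1OCc1ccc(O[Si](C(C)C)(C(C)C)C(C)C)cc1 | intermediate
11 | (2S)-5,7-bis{[4-(triisopropylsilyloxy)phenyl]methoxy}-2-[4-(triisopropylsilyloxy)phenyl]chroman-4-one | O(Cc1ccc(O[Si](C(C)C)(C(C)C)C(C)C)cc1)c1cc(OCc2ccc(O[Si](C(C)C)(C(C)C)C(C)C)cc2)c2c(c1)O[C@H](c1ccc(O[Si](C(C)C)(C(C)C)C(C)C)cc1)CC2=O | intermediate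
12 | (2S)-5,7-bis{[4-(triisopropylsilyloxy)phenyl]methoxy}-2-[4-(triisopropylsilyloxy)phenyl]-4-(trimethylsilyloxy)-2H-chromene | O(Cc1ccc(O[Si](C(C)C)(C(C)C)C(C)C)cc1)c1cc(OCc2ccc(O[Si](C(C)C)(C(C)C)C(C)C)cc2)c2c(c1)O[C@H](c1ccc(O[Si](C(C)C)(C(C)C)C(C)C)cc1)C=C2O[Si](C)(C)C | intermediate (not isolated)
13 | (2R,3R)-5,7-bis{[4-(triisopropylsilyloxy)phenyl]methoxy}-2-[4-(triisopropylsilyloxy)phenyl]-3-(trimethylsilyloxy)chroman-4-one | O(Cc1ccc(O[Si](C(C)C)(C(C)C)C(C)C)cc1)c1cc(OCc2ccc(O[Si](C(C)C)(C(C)C)C(C)C)cc2)c2c(c1)O[C@H](c1ccc(O[Si](C(C)C)(C(C)C)C(C)C)cc1)[C@@H](O[Si](C)(C)C)C2=O | intermediate (not isolated)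
14 | (2R,3R)-3-hydroxy-5,7-bis{[4-(triisopropylsilyloxy)phenyl]methoxy}-2-[4-(triisopropylsilyloxy)phenyl]chroman-4-one | O(Cc1ccc(O[Si](C(C)C)(C(C)C)C(C)C)cc1)c1cc(OCc2ccc(O[Si](C(C)C)(C(C)C)C(C)C)cc2)c2c(c1)O[C@H](c1ccc(O[Si](C(C)C)(C(C)C)C(C)C)cc1)[C@@H](O)C2=O | intermediate
15 | (2R,3R)-3,5,7-trihydroxy-2-[4-(triisopropylsilyloxy)phenyl]chroman-4-one | Oc1cc(O)c2c(c1)O[C@H](c1ccc(O[Si](C(C)C)(C(C)C)C(C)C)cc1)[C@@H](O)C2=O | intermediate
16 | 3-methylbut-2-enyl acetate | CC(C)=CCOC(C)=O | starting material
17 | (2E)-4-hydroxy-3-methylbut-2-en-1-yl acetate | C/C(=C\COC(C)=O)CO | intermediate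
18 | (2E)-4-[(tert-butyldimethylsilyl)oxy]-3-methylbut-2-en-1-yl acetate | C/C(=C\COC(C)=O)CO[Si](C)(C)C(C)(C)C | intermediate
19 | (2E)-4-[(tert-butyldimethylsilyl)oxy]-3-methylbut-2-en-1-ol | C/C(=C\CO)CO[Si](C)(C)C(C)(C)C | intermediate
20 | (2R,3R)-7-{[(2E)-4-[(tert-butyldimethylsilyl)oxy]-3-methylbut-2-en-1-yl]oxy}-3,5-dihydroxy-2-[4-(triisopropylsilyloxy)phenyl]chroman-4-one | C/C(=C\COc1cc(O)c2c(c1)O[C@H](c1ccc(O[Si](C(C)C)(C(C)C)C(C)C)cc1)[C@@H](O)C2=O)CO[Si](C)(C)C(C)(C)C | intermediate
21 | (2R,3R)-3,5-dihydroxy-7-{[(2E)-4-hydroxy-3-methylbut-2-en-1-yl]oxy}-2-(4-hydroxyphenyl)chroman-4-one | C/C(=C\COc1cc(O)c2c(c1)O[C@H](c1ccc(O)cc1)[C@@H](O)C2=O)CO | target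

## Step count and least certain steps

Total: 15 steps (steps 7 and 9 are each one telescoped operation). Longest linear sequence: 12 steps (1, 2, 3, 4, 5, 6, 7, 8, 9, 10, 14, 15). Steps 11 to 13 form a three-step branch that joins at step 14.

Step 8 (key step). What may go wrong: capture of the carbenoid by the ether oxygen O1 (oxonium ylide formation and [1,2]-shift of the benzylic group, which would contract the new ring to a benzofuranone), carbenoid dimerisation if the diazoketone accumulates, or poor discrimination between the two enantiotopic benzylic hydrogens. The fallback builds the C2–aryl bond by asymmetric conjugate addition instead; it sets out from 7 and comes back to the route at 11. Condensation of 7 with N,N-dimethylformamide dimethyl acetal gives the enaminone (2E)-3-(dimethylamino)-1-{2-hydroxy-4,6-bis{[4-(triisopropylsilyloxy)phenyl]methoxy}phenyl}prop-2-en-1-one F1, which closes under mild acid (AcOH) to the chromone 5,7-bis{[4-(triisopropylsilyloxy)phenyl]methoxy}-4H-chromen-4-one F2. The ring-B donor comes from commercial 4-bromophenol: silylation (i-Pr3SiCl, imidazole) gives (4-bromophenoxy)triisopropylsilane F3, and bromine–lithium exchange (n-BuLi), B(Oi-Pr)3 and hydrolysis with dilute HCl give [4-(triisopropylsilyloxy)phenyl]boronic acid F4. Enantioselective conjugate addition of F4 to F2 with Pd(OCOCF3)2 and the enantiomer of the pyridine–oxazoline ligand t-BuPyOX that delivers the 2S product then gives 11.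

Step 9. What may go wrong: loss of C2 configuration through Lewis-acid-assisted ionisation of the C2–O1 bond or reversible 6π ring opening of the chromene-type enol ether 12, protodesilylation of 12 back to 11 by the carboxylic acid that forms, or epoxidation on the face syn to ring B. The fallback oxidises the alkene instead of the enol ether and runs from 11 to 14. NaBH4 in MeOH reduces 11 to the 2,4-cis alcohol (2S,4S)-5,7-bis{[4-(triisopropylsilyloxy)phenyl]methoxy}-2-[4-(triisopropylsilyloxy)phenyl]chroman-4-ol F5. Dehydration with the Burgess reagent gives the flav-3-ene (2S)-5,7-bis{[4-(triisopropylsilyloxy)phenyl]methoxy}-2-[4-(triisopropylsilyloxy)phenyl]-2H-chromene F6. Dihydroxylation with catalytic OsO4 and N-methylmorpholine N-oxide, anti to ring B, gives the diol (2R,3S,4S)-5,7-bis{[4-(triisopropylsilyloxy)phenyl]methoxy}-2-[4-(triisopropylsilyloxy)phenyl]chromane-3,4-diol F7. MnO2 then oxidises only the benzylic C4 hydroxyl and returns to the route at 14.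

Step 4. What may go wrong: alkylation of an ortho hydroxyl in competition with the para hydroxyl, C-benzylation of the phloroglucinol nucleus by the ionisable bromide, or carbonate-induced desilylation of 4 followed by quinone methide polymerisation. The fallback runs from 5 and 3 directly to 6 by Mitsunobu etherification with one equivalent of 3 (PPh3, diisopropyl azodicarboxylate, THF, 0 °C). It activates the alcohol instead of the phenoxide, lets the most acidic phenol act as pronucleophile and needs neither base nor the benzylic bromide; it makes no new compound (F0).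

Step 10. What may go wrong: over-reduction, that is hydrogenolysis of the benzylic C2–O1 bond with opening of ring C, reduction of the C4 carbonyl, or partial loss of the aryl silyl ether on the catalyst. The fallback runs from 14 to 15 by acidolysis of the two 4-silyloxybenzyl ethers (CF3CO2H in CH2Cl2, 0 °C, pentamethylbenzene as cation trap); it makes no new compound (F0).

Step 14. What may go wrong: activation of the 3-hydroxyl instead of 19 (dehydration towards the flavonol), allylic transposition by SN2′ attack, or further alkylation at O5. The fallback is a phenoxide alkylation and runs from 19 and 15 to 20. Appel bromination of 19 (CBr4, PPh3, CH2Cl2, 0 °C) gives tert-butyl{[(2E)-4-bromo-2-methylbut-2-en-1-yl]oxy}dimethylsilane F8, which alkylates the 7-phenoxide of 15 generated with KHCO3 in DMF at room temperature to give 20.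

## Further compounds

F1 | step 8 | (2E)-3-(dimethylamino)-1-{2-hydroxy-4,6-bis{[4-(triisopropylsilyloxy)phenyl]methoxy}phenyl}prop-2-en-1-one | CN(C)/C=C/C(=O)c1c(O)cc(OCc2ccc(O[Si](C(C)C)(C(C)C)C(C)C)cc2)cc1OCc1ccc(O[Si](C(C)C)(C(C)C)C(C)C)cc1
F2 | step 8 | 5,7-bis{[4-(triisopropylsilyloxy)phenyl]methoxy}-4H-chromen-4-one | O=c1ccoc2cc(OCc3ccc(O[Si](C(C)C)(C(C)C)C(C)C)cc3)cc(OCc3ccc(O[Si](C(C)C)(C(C)C)C(C)C)cc3)c12
F3 | step 8 | (4-bromophenoxy)triisopropylsilane | Brc1ccc(O[Si](C(C)C)(C(C)C)C(C)C)cc1
F4 | step 8 | [4-(triisopropylsilyloxy)phenyl]boronic acid | OB(O)c1ccc(O[Si](C(C)C)(C(C)C)C(C)C)cc1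
F5 | step 9 | (2S,4S)-5,7-bis{[4-(triisopropylsilyloxy)phenyl]methoxy}-2-[4-(triisopropylsilyloxy)phenyl]chroman-4-ol | O(Cc1ccc(O[Si](C(C)C)(C(C)C)C(C)C)cc1)c1cc(OCc2ccc(O[Si](C(C)C)(C(C)C)C(C)C)cc2)c2c(c1)O[C@H](c1ccc(O[Si](C(C)C)(C(C)C)C(C)C)cc1)C[C@@H]2O
F6 | step 9 | (2S)-5,7-bis{[4-(triisopropylsilyloxy)phenyl]methoxy}-2-[4-(triisopropylsilyloxy)phenyl]-2H-chromene | O(Cc1ccc(O[Si](C(C)C)(C(C)C)C(C)C)cc1)c1cc(OCc2ccc(O[Si](C(C)C)(C(C)C)C(C)C)cc2)c2c(c1)O[C@H](c1ccc(O[Si](C(C)C)(C(C)C)C(C)C)cc1)C=C2
F7 | step 9 | (2R,3S,4S)-5,7-bis{[4-(triisopropylsilyloxy)phenyl]methoxy}-2-[4-(triisopropylsilyloxy)phenyl]chromane-3,4-diol | O(Cc1ccc(O[Si](C(C)C)(C(C)C)C(C)C)cc1)c1cc(OCc2ccc(O[Si](C(C)C)(C(C)C)C(C)C)cc2)c2c(c1)O[C@H](c1ccc(O[Si](C(C)C)(C(C)C)C(C)C)cc1)[C@@H](O)[C@H]2O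
F0 | step 4 | none | none
F0 | step 10 | none | none
F8 | step 14 | tert-butyl{[(2E)-4-bromo-2-methylbut-2-en-1-yl]oxy}dimethylsilane | C/C(=C\CBr)CO[Si](C)(C)C(C)(C)C
A1 | alternative 1 | (2S)-5,7-bis(methoxymethoxy)-2-[4-(methoxymethoxy)phenyl]-2H-chromene | COCOc1cc(OCOC)c2c(c1)O[C@H](c1ccc(OCOC)cc1)C=C2
A2 | alternative 1 | 1-ethenyl-2,4-bis(methoxymethoxy)-6-{[(1S)-1-[4-(methoxymethoxy)phenyl]prop-2-en-1-yl]oxy}benzene | C=Cc1c(OCOC)cc(OCOC)cc1O[C@H](c1ccc(OCOC)cc1)C=C
A3 | alternative 2 | (2R,3R)-5,7-bis(benzyloxy)-2-[4-(benzyloxy)phenyl]-3-hydroxychroman-4-one | O(Cc1ccccc1)c1cc(OCc2ccccc2)c2c(c1)O[C@H](c1ccc(OCc3ccccc3)cc1)[C@@H](O)C2=O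
A4 | alternative 2 | (2R,3R)-3-[3,5-bis(benzyloxy)phenoxy]-3-[4-(benzyloxy)phenyl]-2-hydroxypropanoic acid | O(Cc1ccccc1)c1cc(OCc2ccccc2)cc(c1)O[C@H](c1ccc(OCc2ccccc2)cc1)[C@@H](O)C(O)=O
A5 | alternative 3 | (2R,3R)-3,5,7-tris(benzyloxy)-2-[4-(benzyloxy)phenyl]chroman-4-one | O(Cc1ccccc1)c1cc(OCc2ccccc2)c2c(c1)O[C@H](c1ccc(OCc3ccccc3)cc1)[C@@H](OCc1ccccc1)C2=O
A6 | alternative 3 | (2R,3R)-2-(benzyloxy)-1-[2,4-bis(benzyloxy)-6-fluorophenyl]-3-[4-(benzyloxy)phenyl]-3-hydroxypropan-1-one | O[C@H](c1ccc(OCc2ccccc2)cc1)[C@@H](OCc1ccccc1)C(=O)c1c(F)cc(OCc2ccccc2)cc1OCc1ccccc1
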